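The readings were generated by integration with constants of no real substance.

Follow the gap.

| flask | substrate | reagent | temperature | remark | time |
|---|---|---|---|---|---|
| cedar | 0.020 M | 0.048 M | 61 °C | run made earlier |  |
| alder | 0.030 M | 0.048 M | 75 °C | run made earlier |  |
| ash | 0.040 M | 0.096 M | 61 °C | run made earlier |  |
| Tuesday's | 0.040 M | 0.0480 M | 55 °C |  | 15 h |
| Monday's | 0.040 M | 0.0480 M |  | at 55 °C until 5.0 h, from then on at 80 °C | 15 h |
| Sunday's | 0.040 M | 0.0480 M | 80 °C |  | 15 h |

| run | time / h | product / % | substrate / % |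
|---|---|---|---|
| cedar | 1.33 | 7.3 | 20.8 |
| cedar | 2.00 | 12.7 | 8.8 |
| cedar | 3.00 | 21.5 | 2.7 |
| cedar | 5.00 | 35.8 | 0 |
| cedar | 8.00 | 52.4 | 0.3 |
| cedar | 12.0 | 65.9 | 0.1 |
| cedar | 20.0 | 80.4 | 0.3 |
| alder | 0.500 | 8.3 | 6.2 |
| alder | 0.667 | 11.9 | 2.8 |
| alder | 1.00 | 18.0 | 0 |
| alder | 2.00 | 35.0 | 0 |
| alder | 3.00 | 46.2 | 0.6 |
| alder | 4.00 | 54.6 | 0 |
| alder | 8.00 | 73.2 | 0.3 |
| ash | 1.33 | 13.7 | 20.1 |
| ash | 2.50 | 31.1 | 4.9 |
| ash | 5.00 | 55.9 | 0 |
| ash | 10.0 | 79.9 | 0 |
| ash | 20.0 | 92.5 | 0 |

(each reading ± 0.5 percentage points)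



* which flask leads in amount of product, in percent of the substrate charged ("all alike" within 1.5 percentage points) (Tuesday's / Monday's / Sunday's / all alike)
* how much product is there at the end, in percent of the substrate charged: Tuesday's
* how much product is there at the end, in percent of the substrate charged: Monday's
* how much product is there at the end, in percent of the substrate charged: Sunday's

In the cedar run the substrate is down to 2.7% at 3.00 h while product stands at 21.5%, so the remainder is unseen, and the later readings show product still growing after the substrate has gone: call the unseen form an intermediate. Take the substrate as intermediate from the start, with reagent meeting it in a second-order step of constant k. Each product then takes one reagent and one intermediate, so their difference, the gap, stays frozen. With x the fraction of the charge turned into product: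

ln(c(reagent)/c(intermediate)) rises by k × gap per hour

x = (E − 1)/(E − charged substrate/charged reagent), with E = exp(gap × D)

Here D is the dose, the sum of k times hours at each temperature.

Turned round, the last cedar reading gives k = 2.18 L mol⁻¹ h⁻¹ at 61 °C. The ash reading at 10.0 h, with other charges, gives 2.14 L mol⁻¹ h⁻¹, close to it. The last alder reading gives 4.90 L mol⁻¹ h⁻¹ at 75 °C. A straight line of ln k against temperature then reaches 6.54 L mol⁻¹ h⁻¹ at 80 °C and 1.54 L mol⁻¹ h⁻¹ at 55 °C.

Sunday's dose is 98.1 L mol⁻¹. Two extremes bracket Sunday's flask. With reagent frozen at its charge (pseudo-first-order), x = 1 − exp(−D × c(reagent)) = 99.1%. With reagent charged equal to the substrate, x = D × c(substrate)/(1 + D × c(substrate)) = 79.7%. In this reckoning Sunday's reagent falls from its charge yet stays above the intermediate by the gap of 0.00800 M, so the reckoned flask lies between. My own reckoning: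

Tuesday's: D = 23.1 L mol⁻¹, x = 55.0%

Monday's: D = 73.1 L mol⁻¹, x = 82.7%

Sunday's: x = 87.7%, more than the other two

The forecast says 54% for Tuesday's, 73% for Monday's and 74.5% for Sunday's, lower than this reckoning on Monday's and on Sunday's, with Sunday's ahead and “Monday's nearly catches it”.

The simulation gives 53.9% for Tuesday's, 82.8% for Monday's and 87.7% for Sunday's, so Sunday's leads.

    substrate → intermediate (k = 0.150 min⁻¹, Ea = 107 kJ mol⁻¹)
    reagent + intermediate → product (k = 0.130 L mol⁻¹ min⁻¹, Ea = 56.0 kJ mol⁻¹)
    substrate ⇌ dormant form (K = 13.0, k = 0.00790 min⁻¹, Ea = 110 kJ mol⁻¹, ΔH = −58.0 kJ mol⁻¹)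
    (constants at 80 °C)

Sunday's dose of 98.1 L mol⁻¹ at a gap of 0.00800 M gave 87.7%, and that flask holds 87.7%. A neighbouring flask, Sunday's with reagent cut to 0.012 M (0.300 equiv), keeps temperature and time and so the same dose, but its gap turns negative, −0.0280 M. The same line gives 28.6%. That flask gives 29.0% of product, its reagent is down to 3.23% of its own charge, and 68.0% of the substrate charged still stands as intermediate at 15.0 h.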